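**Plan**

- Target locants: C1 CHOH, C2 CH2, C3 CHOAc, C4(Me)=C5, C6 lactone O–CH, C7 ring-fusion CH, C8 acyloxy CH, C9=C10(Me), C11=C13, C12 lactone C=O. The enabling feature is the lone C2 methylene in the ten-membered ring, flanked by the C1 carbinol and the anti C3 acetate. This is the imprint of a methyl-ketone/aldehyde aldol followed by Evans–Tishchenko reduction, which leaves the ester on the aldol oxygen.
- Retrosynthetic cuts, in order: C2–C3 together with C1–H and O3–acetyl (step 17); C1–C10 (Stille, then bromination); O8–acyl; C4=C5 (Still–Gennari); O6–C12 (lactonisation); C11=C13 (Mannich methylenation); C9=C10 (Stork–Zhao); C7–C11 (Wittig, hydrogenation).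
- Forward: the furanose of diacetone-D-glucose supplies C5–C9 (sugar C1–C5). The γ-lactone closes on O6 in step 8 while O8 is still the furanose oxygen, the furanose is opened by olefination in step 9, and the ten-membered ring closes last.
- Stereochemistry: C6 and C8 are C2 and C4 of D-glucose; C7 comes from exo-face hydrogenation (allo); both alkenes are made Z by kinetic olefinations; C2′ comes from (R)-2-methylbutanoic acid; C3 comes from the face of the macro-aldol; C1 follows anti from C3 by intramolecular hydride transfer.

Key step: step 17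

Remark: the macro-aldol is assumed to expose the C3 aldehyde face that leads to the 3S aldolate. Compound 4 is carried as an alkene-isomer mixture, and 11, 14, 15 and 19 as epimer mixtures at centres that are later flattened or oxidised.

**Route**

Step 1
Reactants: 1 diacetone-D-glucose (1,2:5,6-di-O-isopropylidene-α-D-glucofuranose)
Product: 2 1,2:5,6-di-O-isopropylidene-α-D-ribo-hexofuranos-3-ulose
Conditions: Dess–Martin periodinane, CH2Cl2, rt
Reagents that add atoms: none
Why: Dess–Martin oxidation converts the hindered secondary alcohol at sugar C3 into the ketone without touching either acetonide or the adjacent stereocentres, a standard entry to this ulose.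

Step 2
Reactants: 2 the 3-ulose; 3 ethyl (triphenylphosphoranylidene)acetate
Product: 4 ethyl 2-(3-deoxy-1,2:5,6-di-O-isopropylidene-α-D-ribo-hexofuranos-3-ylidene)acetate (alkene isomers)
Conditions: toluene, 80 °C
Reagents that add atoms: none
Why: Wittig olefination with the stabilised ylide is well known on this furanosulose and installs the two-carbon arm (future C11–C12) as an exocyclic enoate whose geometry is irrelevant because step 3 saturates it.

Step 3
Reactants: 4 the exocyclic enoate
Product: 5 3-deoxy-3-C-(2-ethoxy-2-oxoethyl)-1,2:5,6-di-O-isopropylidene-α-D-allofuranose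
Conditions: H2 (1 atm), Pd/C, EtOAc, rt
Reagents that add atoms: none
Why: Heterogeneous hydrogenation adds hydrogen to the exo face of the cis-fused bicycle, opposite the 1,2-acetonide, so that the acetate arm becomes cis to O2 (allo configuration), which fixes the future C7 relative to C6 and C8.

Step 4
Reactants: 5 the allo ester
Product: 7 3-deoxy-3-C-(2-ethoxy-2-oxoethyl)-1,2-O-isopropylidene-α-D-ribo-pentodialdo-1,4-furanose, via 5,6-diol 6 (not isolated)
Conditions: H5IO6, EtOAc, rt
Reagents that add atoms: none
Why: Periodic acid in ethyl acetate hydrolyses the terminal acetonide selectively and cleaves the released glycol in the same flask (glycol cleavage), the ring-fused 1,2-acetonide surviving and the C4 centre being stable because its substituent is already trans to the C3 arm.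

Step 5
Reactants: 7 the pentodialdofuranose; 8 ethyltriphenylphosphonium iodide
Product: 9 (5Z)-3,5,6,7-tetradeoxy-3-C-(2-ethoxy-2-oxoethyl)-6-iodo-1,2-O-isopropylidene-α-D-ribo-hept-5-enofuranose
Conditions: 8, n-BuLi, THF, rt; I2, −78 °C; NaN(SiMe3)2, −20 °C; then 7, −78 °C to rt
Reagents that add atoms: iodine, SMILES [I][I]
Why: Stork–Zhao olefination with the α-iodoethylidene ylide gives the (Z)-2-iodoalkene under kinetic control (iodine cis to the furanose carbon, the future C8), the ester being inert to the ylide at −78 °C, and the iodide is a masked C1 acyl group that tolerates every step up to 15.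

Step 6
Reactants: 9 the (Z)-vinyl iodide
Product: 11 Mannich base of 9 (CH2NMe2 on the ester α-carbon; both C11 epimers), via lithium enolate 10 (not isolated)
Conditions: LiN(i-Pr)2, THF, −78 °C; CH2=NMe2+ I−, −78 °C to rt
Reagents that add atoms: Eschenmoser's salt (N,N-dimethylmethyleneiminium iodide), SMILES C=[N+](C)C.[I-]
Why: Ester enolate aminomethylation with the preformed iminium salt (Mannich reaction) places the future C13 on C11; LDA at −78 °C does not attack the vinyl iodide, no β-leaving group is present, and the new centre is of no consequence because it becomes sp2 in step 7.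

Step 7
Reactants: 11 the Mannich base
Product: 13 (5Z)-3,5,6,7-tetradeoxy-3-C-[1-(ethoxycarbonyl)ethenyl]-6-iodo-1,2-O-isopropylidene-α-D-ribo-hept-5-enofuranose, via methiodide 12 (not isolated)
Conditions: MeI, THF, rt; then NaHCO3 (aq), CH2Cl2, rt
Reagents that add atoms: none
Why: Exhaustive N-methylation followed by mild-base E1cB (Hofmann-type) elimination of trimethylamine is the standard second half of an α-methylenation and gives the acrylate without affecting acetonide or vinyl iodide.

Step 8
Reactants: 13 the acrylate
Product: 15 cis-fused lactol–lactone (α-methylene-γ-lactone O6–C12 fused to the furanose hemiacetal at C5 whose ring oxygen is O8; (Z)-2-iodoprop-1-enyl on C8; anomers), via hydroxy ester lactol 14 (not isolated)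
Conditions: CF3CO2H/H2O (9:1), 0 °C to rt; toluene azeotrope
Reagents that add atoms: none
Why: Acid hydrolysis of the isopropylidene acetal frees O2 and the anomeric hydroxyl, and O2 closes onto the cis-disposed acrylate ester by 5-exo-trig lactonisation to the cis-fused α-methylene-γ-lactone, whereas O4 (the future O8) stays locked in the furanose hemiacetal and cannot compete; no stereocentre other than the anomeric one is affected.

Step 9
Reactants: 15 the lactol–lactone; 16 ethyl 2-[bis(2,2,2-trifluoroethoxy)phosphoryl]propanoate
Product: 17 ethyl (Z)-3-{3-[(Z)-1-hydroxy-3-iodobut-2-enyl]-4-methylene-5-oxotetrahydrofuran-2-yl}-2-methylprop-2-enoate (2,3-cis lactone; C6, C7, C8 as in 30)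
Conditions: 16 (slight excess over base), KN(SiMe3)2, 18-crown-6, THF, −78 °C; then 15, −78 to −20 °C
Reagents that add atoms: none
Why: Still–Gennari olefination of the hydroxy aldehyde that is in equilibrium with the lactol gives the (Z)-2-methyl enoate through fast irreversible collapse of the kinetic adduct of the trifluoroethyl phosphonate, and because the only base present is the weakly basic phosphonate anion the liberated C8 hydroxyl stays protonated and neither lactone migration nor oxa-Michael closure is triggered.

Step 10
Reactants: 17 the hydroxy (Z)-enoate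
Product: 18 C8 triethylsilyl ether of 17
Conditions: Et3SiOTf, 2,6-lutidine, CH2Cl2, −78 °C
Reagents that add atoms: triethylsilyl trifluoromethanesulfonate, SMILES CC[Si](CC)(CC)OS(=O)(=O)C(F)(F)F
Why: Silylation of the secondary allylic alcohol with the silyl triflate and a hindered pyridine base is fast at −78 °C and removes O8 from the lactone and lactol equilibria of the next two steps.

Step 11
Reactants: 18 the silyl ether
Product: 19 (Z)-3-{5-hydroxy-3-[(Z)-3-iodo-1-(triethylsilyloxy)but-2-enyl]-4-methylenetetrahydrofuran-2-yl}-2-methylprop-2-en-1-ol (lactol epimers)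
Conditions: i-Bu2AlH, CH2Cl2, −78 °C; aq. KNaC4H4O6 work-up
Reagents that add atoms: none
Why: DIBAL reduction takes the conjugated ester to the (Z)-allylic alcohol and stops the α-methylene lactone at the lactol stage by 1,2-addition (stable tetrahedral aluminate at −78 °C), leaving silyl ether, vinyl iodide and both alkene geometries intact.

Step 12
Reactants: 19 the lactol allylic alcohol
Product: 20 (Z)-3-{3-[(Z)-3-iodo-1-(triethylsilyloxy)but-2-enyl]-4-methylene-5-oxotetrahydrofuran-2-yl}-2-methylprop-2-enal
Conditions: MnO2 (activated, excess), CH2Cl2, rt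
Reagents that add atoms: none
Why: Allylic oxidation with MnO2 converts the primary allylic alcohol into the (Z)-enal and the allylic hemiacetal back into the α-methylene lactone under neutral conditions, in which the lactol is not expected to open and the Z-enal not to isomerise.

Step 13
Reactants: 20 the silylated enal lactone
Product: 21 (Z)-3-{3-[(Z)-1-hydroxy-3-iodobut-2-enyl]-4-methylene-5-oxotetrahydrofuran-2-yl}-2-methylprop-2-enal
Conditions: HF·pyridine, pyridine, THF, 0 °C
Reagents that add atoms: none
Why: Buffered fluoride cleavage of the triethylsilyl ether is mild enough for enal, α-methylene lactone and vinyl iodide, and the neutral medium gives the free hydroxyl no chance to migrate the lactone.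

Step 14
Reactants: 21 the C8 alcohol; 22 (R)-2-methylbutanoic acid
Product: 23 C8 (R)-2-methylbutanoate of 21
Conditions: DCC, DMAP (cat.), CH2Cl2, 0 °C
Reagents that add atoms: none
Why: Steglich esterification acylates the secondary allylic alcohol with the enantiopure acid, whose α-centre bears only alkyl groups and is not epimerised by way of the O-acylisourea, while cold, catalytic DMAP spares the Z-enal.

Step 15
Reactants: 23 the (Z)-vinyl iodide ester; 24 tributyl(1-ethoxyvinyl)stannane
Product: 25 2-ethoxydiene (23 with C(OEt)=CH2 in place of iodine; C9=C10 still Z)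
Conditions: Pd(PPh3)4 (cat.), CuI, CsF, DMF, rt
Reagents that add atoms: none
Why: Stille coupling of the (Z)-alkenyl iodide with the α-ethoxyvinylstannane proceeds with retention of geometry, and copper- and fluoride-accelerated transmetalation at room temperature lets the alkenylpalladium intermediate couple before it can insert into the exo-methylene or ionise an allylic ester.

Step 16
Reactants: 25 the 2-ethoxydiene
Product: 26 seco bromomethyl ketone, (Z)-5-bromo-3-methyl-1-{2-[(Z)-2-methyl-3-oxoprop-1-enyl]-4-methylene-5-oxotetrahydrofuran-3-yl}-4-oxopent-2-enyl (R)-2-methylbutanoate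
Conditions: N-bromosuccinimide, THF/H2O, 0 °C
Reagents that add atoms: N-bromosuccinimide, SMILES O=C1CCC(=O)N1Br; water, SMILES O
Why: Electrophilic bromination of the terminal carbon of the enol ether and hydrolysis of the resulting oxocarbenium ion give the bromomethyl ketone directly (bromination of an enol ether), the electron-poor alkenes and the aldehyde being inert to NBS at 0 °C.

Step 17
Reactants: 26 the seco bromomethyl ketone; 27 acetaldehyde
Product: 30 CNP0282531.1 (target), via samarium enolate 28 (not isolated), via samarium aldolate 29 (not isolated)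
Conditions: SmI2 (0.1 M in THF, 2.2 equiv) added slowly to 26 (0.002 M in THF), −78 °C; then 27 (excess), −78 to −10 °C; pH 7 buffer
Reagents that add atoms: none
Why: Proposed new method: two single-electron transfers from SmI2 cleave the C2–Br bond to the trivalent samarium enolate 28, whose C2 adds to the C3 aldehyde to give the aldolate 29, and this trivalent samarium alkoxide then binds acetaldehyde as a hemiacetal and passes its hydride to the C1 ketone through a six-membered chair, which leaves the acetate on O3 and a samarium alkoxide on C1. The closest known reactions are the SmI2 Reformatsky macrocyclisation of formyl-tethered α-bromo carbonyl compounds and the samarium-catalysed Evans–Tishchenko reduction of β-hydroxy ketones, known separately and joined here through the aldolate they share. The ten-membered carbocycle closes by C2–C3 bond formation in a 10-(enolendo)-exo-trig aldol addition under high dilution, helped by the cis-lactone and the two Z-alkenes, which already bend the chain. C3 is set by the aldehyde face that the cyclisation conformer exposes (substrate control, taken to give 3S), and C1 follows from C3 because the hydride is delivered within the chair (1S). The step needs reduction of the bromo ketone ahead of the enal, the enone and the methylene lactone, and 1,2- rather than conjugate attack of the enolate; these are secured by the very fast reduction of α-bromo ketones by SmI2 at −78 °C without HMPA or a proton source, by adding the reductant to the dilute substrate so that it is never in excess, and by the high affinity of samarium enolates for aldehydes.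

**Compound list**

1 | 1,2:5,6-di-O-isopropylidene-α-D-glucofuranose | CC1(C)OC[C@@H](O1)[C@H]2O[C@@H]3OC(C)(C)O[C@@H]3[C@H]2O | starting material
2 | 1,2:5,6-di-O-isopropylidene-α-D-ribo-hexofuranos-3-ulose | CC1(C)OC[C@@H](O1)[C@H]2O[C@@H]3OC(C)(C)O[C@@H]3C2=O | intermediate
3 | ethyl (triphenylphosphoranylidene)acetate | CCOC(=O)C=P(c1ccccc1)(c1ccccc1)c1ccccc1 | starting material
4 | ethyl 2-(3-deoxy-1,2:5,6-di-O-isopropylidene-α-D-ribo-hexofuranos-3-ylidene)acetate (alkene isomers) | CC1(C)OC[C@@H](O1)[C@H]2O[C@@H]3OC(C)(C)O[C@@H]3C2=CC(=O)OCC | intermediate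
5 | 3-deoxy-3-C-(2-ethoxy-2-oxoethyl)-1,2:5,6-di-O-isopropylidene-α-D-allofuranose | CC1(C)OC[C@@H](O1)[C@H]2O[C@@H]3OC(C)(C)O[C@@H]3[C@@H]2CC(=O)OCC | intermediate
6 | 3-deoxy-3-C-(2-ethoxy-2-oxoethyl)-1,2-O-isopropylidene-α-D-allofuranose (5,6-diol, not isolated) | OC[C@@H](O)[C@H]1O[C@@H]2OC(C)(C)O[C@@H]2[C@@H]1CC(=O)OCC | intermediate
7 | 3-deoxy-3-C-(2-ethoxy-2-oxoethyl)-1,2-O-isopropylidene-α-D-ribo-pentodialdo-1,4-furanose | O=C[C@H]1O[C@@H]2OC(C)(C)O[C@@H]2[C@@H]1CC(=O)OCC | intermediate
8 | ethyltriphenylphosphonium iodide | CC[P+](c1ccccc1)(c1ccccc1)c1ccccc1.[I-] | starting material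
9 | (5Z)-3,5,6,7-tetradeoxy-3-C-(2-ethoxy-2-oxoethyl)-6-iodo-1,2-O-isopropylidene-α-D-ribo-hept-5-enofuranose | C/C(I)=C/[C@H]1O[C@@H]2OC(C)(C)O[C@@H]2[C@@H]1CC(=O)OCC | intermediate
10 | lithium enolate of 9 (not isolated) | C/C(I)=C/[C@H]1O[C@@H]2OC(C)(C)O[C@@H]2[C@@H]1C=C(O[Li])OCC | intermediate
11 | Mannich base of 9 (C11 epimers) | C/C(I)=C/[C@H]1O[C@@H]2OC(C)(C)O[C@@H]2[C@@H]1C(CN(C)C)C(=O)OCC | intermediate
12 | methiodide of 11 (not isolated) | C/C(I)=C/[C@H]1O[C@@H]2OC(C)(C)O[C@@H]2[C@@H]1C(C[N+](C)(C)C)C(=O)OCC.[I-] | intermediate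
13 | (5Z)-3,5,6,7-tetradeoxy-3-C-[1-(ethoxycarbonyl)ethenyl]-6-iodo-1,2-O-isopropylidene-α-D-ribo-hept-5-enofuranose | C/C(I)=C/[C@H]1O[C@@H]2OC(C)(C)O[C@@H]2[C@@H]1C(=C)C(=O)OCC | intermediate
14 | (5Z)-3,5,6,7-tetradeoxy-3-C-[1-(ethoxycarbonyl)ethenyl]-6-iodo-D-ribo-hept-5-enofuranose (anomers, not isolated) | C/C(I)=C/[C@H]1OC(O)[C@H](O)[C@@H]1C(=C)C(=O)OCC | intermediate
15 | cis-fused lactol–lactone (α-methylene-γ-lactone on O6, furanose hemiacetal at C5, ring oxygen O8; anomers) | C/C(I)=C/[C@H]1OC(O)[C@@H]2OC(=O)C(=C)[C@@H]21 | intermediate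
16 | ethyl 2-[bis(2,2,2-trifluoroethoxy)phosphoryl]propanoate | CCOC(=O)C(C)P(=O)(OCC(F)(F)F)OCC(F)(F)F | starting material
17 | ethyl (Z)-3-{3-[(Z)-1-hydroxy-3-iodobut-2-enyl]-4-methylene-5-oxotetrahydrofuran-2-yl}-2-methylprop-2-enoate | C=C1C(=O)O[C@@H](/C=C(/C)C(=O)OCC)[C@H]1[C@H](O)/C=C(/C)I | intermediate
18 | C8 triethylsilyl ether of 17 | C=C1C(=O)O[C@@H](/C=C(/C)C(=O)OCC)[C@H]1[C@H](O[Si](CC)(CC)CC)/C=C(/C)I | intermediate
19 | lactol allylic alcohol (lactol epimers) | C=C1C(O)O[C@@H](/C=C(/C)CO)[C@H]1[C@H](O[Si](CC)(CC)CC)/C=C(/C)I | intermediate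
20 | silylated (Z)-enal α-methylene lactone | C=C1C(=O)O[C@@H](/C=C(/C)C=O)[C@H]1[C@H](O[Si](CC)(CC)CC)/C=C(/C)I | intermediate
21 | C8 alcohol, (Z)-enal α-methylene lactone | C=C1C(=O)O[C@@H](/C=C(/C)C=O)[C@H]1[C@H](O)/C=C(/C)I | intermediate
22 | (R)-2-methylbutanoic acid | CC[C@@H](C)C(=O)O | starting material
23 | C8 (R)-2-methylbutanoate, (Z)-vinyl iodide | C=C1C(=O)O[C@@H](/C=C(/C)C=O)[C@H]1[C@H](OC(=O)[C@H](C)CC)/C=C(/C)I | intermediate
24 | tributyl(1-ethoxyvinyl)stannane | CCCC[Sn](CCCC)(CCCC)C(=C)OCC | starting material
25 | 2-ethoxydiene | C=C1C(=O)O[C@@H](/C=C(/C)C=O)[C@H]1[C@H](OC(=O)[C@H](C)CC)/C=C(/C)C(=C)OCC | intermediate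
26 | seco bromomethyl ketone / (Z)-enal | C=C1C(=O)O[C@@H](/C=C(/C)C=O)[C@H]1[C@H](OC(=O)[C@H](C)CC)/C=C(/C)C(=O)CBr | intermediate
27 | acetaldehyde | CC=O | starting material
28 | samarium enolate of 26 (not isolated) | C=C1C(=O)O[C@@H](/C=C(/C)C=O)[C@H]1[C@H](OC(=O)[C@H](C)CC)/C=C(/C)C(=C)O[Sm](I)I | intermediate
29 | ten-membered samarium aldolate (C3–O–SmI2, C1 ketone; not isolated) | C=C1C(=O)O[C@H]2/C=C(/C)[C@@H](O[Sm](I)I)CC(=O)/C(C)=C\[C@@H](OC(=O)[C@H](C)CC)[C@@H]12 | intermediate
30 | CNP0282531.1, (1S,3S,4Z,6S,7R,8R,9Z)-3-acetoxy-1-hydroxy-8-[(2R)-2-methylbutanoyloxy]germacra-4,9,11(13)-trien-12,6-olide (target locants) | C=C1C(=O)O[C@H]2/C=C(/C)[C@@H](OC(C)=O)C[C@H](O)/C(C)=C\[C@@H](OC(=O)[C@H](C)CC)[C@@H]12 | target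

**Step count and risks**

Total steps: 17. Longest linear sequence: 17 steps (1 to 30); all other reactants are commercial.

Step 17 (bears the label). What may go wrong:
- the samarium aldolate may revert or dehydrate before the hydride transfer;
- acetaldehyde may be lost to pinacol coupling or intercept uncyclised enolate;
- electron transfer to the enal, the enone or the methylene lactone may compete;
- the ring may close on the other aldehyde face.

Fallback (sets out from 26, returns at 30): the cascade is divided into its two known halves. SmI2 Reformatsky macrocyclisation of 26 alone (THF, −78 °C, high dilution, cold quench with pH 7 buffer) would give the ten-membered β-hydroxy ketone F1, whose C3 epimers can be separated and assigned. The 3S epimer would then undergo a separate Evans–Tishchenko reduction (catalytic SmI2, acetaldehyde, THF, −10 °C) to 30.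

Step 9. What may go wrong: slow opening of the lactol, conjugate addition of the phosphonate anion to the methylene lactone, or alkoxide-mediated transfer of the lactone from O6 to the newly freed O8.

Fallback (sets out from 9, returns at 18): the furanose is opened as a dithioacetal before the methylene group exists, so that the olefination runs on a free aldehyde with O8 already silylated. Aqueous CF3CO2H on 9 would give, through the hydroxy ester lactol F2, the saturated lactol–lactone F3. Propane-1,3-dithiol and BF3·OEt2 would open it to the dithiane alcohol F4, and Et3SiOTf/2,6-lutidine would give the silyl ether F5. LDA would form the lactone lithium enolate F6, which Eschenmoser's salt would convert into the Mannich base F7, MeI into the methiodide F8 and NaHCO3 into the α-methylene lactone F9. I2/NaHCO3 in aqueous acetone would release the aldehyde F10, and Still–Gennari olefination of this free aldehyde with 16 would give 18.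

Step 5. What may go wrong: partial loss of iodine from the ylide (giving the iodine-free alkene), erosion of Z selectivity, and low conversion of the hindered α-alkoxy aldehyde.

Fallback (sets out from 7, returns at 9): the trisubstituted alkenyl halide is assembled by cross-coupling instead of olefination. Corey–Fuchs reaction of 7 (CBr4, PPh3) would give the 1,1-dibromoalkene F11. Palladium-catalysed Negishi coupling with MeZnCl (Pd(t-Bu3P)2), which is known to replace selectively the bromine trans to the carbon substituent, would give the (Z)-bromoalkene F12. Copper-catalysed halogen exchange (CuI, NaI, N,N′-dimethylethylenediamine, dioxane, 110 °C) would convert F12 into 9 with retention.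

**Further compounds**

F1 | step 17 | ten-membered β-hydroxy ketone (C3–OH, C1 ketone) | C=C1C(=O)O[C@H]2/C=C(/C)[C@@H](O)CC(=O)/C(C)=C\[C@@H](OC(=O)[C@H](C)CC)[C@@H]12
F2 | step 9 | hydroxy ester lactol with saturated arm (anomers) | C/C(I)=C/[C@H]1OC(O)[C@H](O)[C@@H]1CC(=O)OCC
F3 | step 9 | saturated cis-fused lactol–lactone (anomers) | C/C(I)=C/[C@H]1OC(O)[C@@H]2OC(=O)C[C@@H]21
F4 | step 9 | dithiane alcohol (1,3-dithian-2-yl on C6, lactone on O6, free C8–OH) | O=C1O[C@@H](C2SCCCS2)[C@H](C1)[C@H](O)/C=C(/C)I
F5 | step 9 | C8 triethylsilyl ether of F4 | O=C1O[C@@H](C2SCCCS2)[C@H](C1)[C@H](O[Si](CC)(CC)CC)/C=C(/C)I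
F6 | step 9 | lactone lithium enolate of F5 | C1=C(O[Li])O[C@@H](C2SCCCS2)[C@H]1[C@H](O[Si](CC)(CC)CC)/C=C(/C)I
F7 | step 9 | Mannich base of F5 (C11 epimers) | O=C1O[C@@H](C2SCCCS2)[C@H](C1CN(C)C)[C@H](O[Si](CC)(CC)CC)/C=C(/C)I
F8 | step 9 | methiodide of F7 | O=C1O[C@@H](C2SCCCS2)[C@H](C1C[N+](C)(C)C)[C@H](O[Si](CC)(CC)CC)/C=C(/C)I.[I-]
F9 | step 9 | α-methylene lactone dithiane | C=C1C(=O)O[C@@H](C2SCCCS2)[C@H]1[C@H](O[Si](CC)(CC)CC)/C=C(/C)I
F10 | step 9 | C5 aldehyde, α-methylene lactone, C8 silyl ether | C=C1C(=O)O[C@@H](C=O)[C@H]1[C@H](O[Si](CC)(CC)CC)/C=C(/C)I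
F11 | step 5 | 1,1-dibromoalkene from 7 | BrC(Br)=C[C@H]1O[C@@H]2OC(C)(C)O[C@@H]2[C@@H]1CC(=O)OCC
F12 | step 5 | (Z)-bromoalkene (bromo analogue of 9) | C/C(Br)=C/[C@H]1O[C@@H]2OC(C)(C)O[C@@H]2[C@@H]1CC(=O)OCC
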